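The route rests on disconnecting the γ-lactone at its C12(=O)–C11 bond (locants are defined in the remark below). Because the lactone carbonyl carbon is bonded only to O6 and C11, it is brought in as carbon monoxide: a palladium-catalysed cyclocarbonylation converts cycloheptanol 21, in which the C6 hydroxyl and the C5 ethynyl group are cis on the seven-membered ring, into the cis-fused α-methylene-γ-butyrolactone in one operation, the ring closing when the alkyne inserts into a Pd–CO2R bond to form C12–C11. Convex-face hydrogenation then sets C11. Precursor 21 already carries the C1, C2, C3, C5, C6 and C7 stereocentres, assembled by Claisen rearrangement, Evans aldol reaction, ring-closing metathesis and a transposition–epoxidation–opening relay.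

Key step: step 15

Remark (locants and faces): the carbocycle is numbered C1 (quaternary carbinol carbon bearing the acyl group), C2 (CH–CH3), C3 (CH–O), C4 (CH2), C5 (CH bearing the lactone α-carbon), C6 (CH–O of the lactone), C7 (CH–O of the isobutyrate); the lactone α-carbon, carbonyl carbon and methyl carbon are C11, C12 and C13. β is the face of the seven-membered ring that carries the C1 hydroxyl in the target, α the opposite face. The target is 1β-OH, 2β-CH3, 3α-OH, 5β-C11, 6β-O, 7α-O, 13-CH3 β (H-11 α).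
Remark (assumptions): compounds 1, 2, 5 and 9 are taken as catalogue chemicals; the alkyne is carried as its trimethylsilyl derivative until after the metathesis.

Step 1
Reactants: 1 3-(trimethylsilyl)prop-2-ynal; 2 1-(triphenyl-λ5-phosphanylidene)propan-2-one
Product: 3 (E)-6-(trimethylsilyl)hex-3-en-5-yn-2-one
Conditions: CH2Cl2, rt
Reagents that add atoms: none
Why: Wittig olefination with a stabilised ylide, which should give the (E)-enone because the oxaphosphetane equilibrates to the trans isomer.

Step 2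
Reactants: 3 (E)-6-(trimethylsilyl)hex-3-en-5-yn-2-one
Product: 4 (R,E)-6-(trimethylsilyl)hex-3-en-5-yn-2-ol
Conditions: (S)-2-methyl-CBS-oxazaborolidine (10 mol%), catecholborane, toluene, −78 °C; then MeOH, 1 M NaOH
Reagents that add atoms: none
Why: Corey–Bakshi–Shibata reduction, in which the enynyl group acts as the large and the methyl group as the small ketone substituent, so that the (S)-catalyst should deliver hydride 1,2 to give the (R)-allylic alcohol.

Step 3
Reactants: 4 (R,E)-6-(trimethylsilyl)hex-3-en-5-yn-2-ol; 5 triethyl orthoacetate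
Product: 7 ethyl (R,E)-3-[(trimethylsilyl)ethynyl]hex-4-enoate, via ketene acetal 6 (not isolated)
Conditions: EtCO2H (cat.), 140 °C, removal of EtOH
Reagents that add atoms: none
Why: Johnson–Claisen rearrangement through a chair transition state with the carbinol methyl group equatorial, which should transfer the (R)-carbinol configuration suprafacially to the new C5 stereocentre (R) and leave an (E)-propenyl group.

Step 4
Reactants: 7 ethyl (R,E)-3-[(trimethylsilyl)ethynyl]hex-4-enoate
Product: 8 (R,E)-3-[(trimethylsilyl)ethynyl]hex-4-enal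
Conditions: i-Bu2AlH (1.05 equiv), CH2Cl2, −78 °C; then MeOH, aq. KNaC4H4O6
Reagents that add atoms: none
Why: Partial ester reduction with i-Bu2AlH, which stops at the tetrahedral aluminium hemiacetal at −78 °C and releases the aldehyde on work-up without touching C5.

Step 5
Reactants: 8 (R,E)-3-[(trimethylsilyl)ethynyl]hex-4-enal; 9 (S)-4-benzyl-3-propanoyloxazolidin-2-one
Product: 11 (S)-4-benzyl-3-[(2S,3R,5R,E)-3-hydroxy-2-methyl-5-[(trimethylsilyl)ethynyl]oct-6-enoyl]oxazolidin-2-one, via boron enolate 10 (not isolated)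
Conditions: Bu2BOTf, Et3N, CH2Cl2, −78 to 0 °C; then 8, −78 to 0 °C; then pH 7 buffer, MeOH, H2O2
Reagents that add atoms: none
Why: Evans syn-aldol reaction, in which the (Z)-boron enolate reacts through a Zimmerman–Traxler chair with the auxiliary shielding one enolate face, which should set C2 (S) and C3 (R) under reagent control irrespective of the remote C5 centre.

Step 6
Reactants: 11 (S)-4-benzyl-3-[(2S,3R,5R,E)-3-hydroxy-2-methyl-5-[(trimethylsilyl)ethynyl]oct-6-enoyl]oxazolidin-2-one
Product: 12 (2S,3R,5R,E)-3-hydroxy-N-methoxy-N,2-dimethyl-5-[(trimethylsilyl)ethynyl]oct-6-enamide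
Conditions: MeONHMe·HCl, AlMe3, CH2Cl2, 0 °C to rt
Reagents that add atoms: N,O-dimethylhydroxylamine hydrochloride, CNOC.Cl
Why: Aluminium amide transamidation, which cleaves the exocyclic acyl–N bond of the β-hydroxy imide and gives the Weinreb amide without epimerising C2.

Step 7
Reactants: 12 (2S,3R,5R,E)-3-hydroxy-N-methoxy-N,2-dimethyl-5-[(trimethylsilyl)ethynyl]oct-6-enamide
Product: 13 (2S,3R,5R,E)-3-[(tert-butyldimethylsilyl)oxy]-N-methoxy-N,2-dimethyl-5-[(trimethylsilyl)ethynyl]oct-6-enamide
Conditions: t-BuMe2SiOTf, 2,6-lutidine, CH2Cl2, −78 °C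
Reagents that add atoms: tert-butyldimethylsilyl trifluoromethanesulfonate, CC(C)(C)[Si](C)(C)OS(=O)(=O)C(F)(F)F
Why: Silylation of the secondary alcohol with a silyl triflate and a hindered base, so that the C3 oxygen is masked during the enone, epoxide and enolate chemistry that follows.

Step 8
Reactants: 13 (2S,3R,5R,E)-3-[(tert-butyldimethylsilyl)oxy]-N-methoxy-N,2-dimethyl-5-[(trimethylsilyl)ethynyl]oct-6-enamide
Product: 14 (4S,5R,7R,E)-5-[(tert-butyldimethylsilyl)oxy]-4-methyl-7-[(trimethylsilyl)ethynyl]deca-1,8-dien-3-one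
Conditions: CH2=CHMgBr, THF, 0 °C; then cold aq. HCl
Reagents that add atoms: vinylmagnesium bromide, C=C[Mg]Br
Why: Weinreb ketone synthesis, in which the chelated tetrahedral magnesium adduct prevents over-addition and collapses to the vinyl ketone only on acidic work-up.

Step 9
Reactants: 14 (4S,5R,7R,E)-5-[(tert-butyldimethylsilyl)oxy]-4-methyl-7-[(trimethylsilyl)ethynyl]deca-1,8-dien-3-one
Product: 15 (4R,6R,7S)-6-[(tert-butyldimethylsilyl)oxy]-7-methyl-4-[(trimethylsilyl)ethynyl]cyclohept-2-en-1-one
Conditions: second-generation Grubbs catalyst RuCl2(=CHPh)(PCy3)(H2IMes) (5 mol%), CH2Cl2 (2 mM), 40 °C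
Reagents that add atoms: none
Why: Ring-closing metathesis between the vinyl ketone and the propenyl group, which should close the cycloheptenone with loss of propene while the silyl-capped alkyne stays inert.

Step 10
Reactants: 15 (4R,6R,7S)-6-[(tert-butyldimethylsilyl)oxy]-7-methyl-4-[(trimethylsilyl)ethynyl]cyclohept-2-en-1-one
Product: 17 1α-acetyl-3α-(tert-butyldimethylsilyloxy)-2β-methyl-5β-[(trimethylsilyl)ethynyl]cyclohept-6-en-1β-ol, via enol ether carbinol 16 (not isolated)
Conditions: CH2=CHOEt, t-BuLi, THF, −78 to 0 °C; then 15, −78 °C; then 1 M aq. HCl, THF, 0 °C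
Reagents that add atoms: ethyl vinyl ether, C=COCC; water, O
Why: 1,2-Addition of 1-ethoxyvinyllithium (an acetyl anion equivalent) to the enone carbonyl, expected anti to the adjacent C2 methyl group so that the new C1 hydroxyl is β, followed by mild hydrolysis of the enol ether to the methyl ketone.

Step 11
Reactants: 17 1α-acetyl-3α-(tert-butyldimethylsilyloxy)-2β-methyl-5β-[(trimethylsilyl)ethynyl]cyclohept-6-en-1β-ol
Product: 18 1α-acetyl-3α-(tert-butyldimethylsilyloxy)-5β-ethynyl-2β-methylcyclohept-6-en-1β-ol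
Conditions: K2CO3 (cat.), MeOH, rt
Reagents that add atoms: none
Why: Base-catalysed methanolysis of the alkynyl C–Si bond, which frees the terminal alkyne while the silyl ether and the tertiary α-ketol are left alone.

Step 12
Reactants: 18 1α-acetyl-3α-(tert-butyldimethylsilyloxy)-5β-ethynyl-2β-methylcyclohept-6-en-1β-ol
Product: 19 1-acetyl-3α-(tert-butyldimethylsilyloxy)-5β-ethynyl-2β-methylcyclohept-1(7)-en-6β-ol
Conditions: Ph3SiOReO3 (5 mol%), Et2O, 0 °C
Reagents that add atoms: none
Why: Rhenium-oxo-catalysed 1,3-transposition of the tertiary allylic alcohol, a suprafacial [3,3] shift of the perrhenate ester that should move the β-oxygen from C1 to C6 (cis to the C5 ethynyl group) and is driven by conjugation of the new C1=C7 bond with the acetyl group.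

Step 13
Reactants: 19 1-acetyl-3α-(tert-butyldimethylsilyloxy)-5β-ethynyl-2β-methylcyclohept-1(7)-en-6β-ol
Product: 20 1α-acetyl-1β,7β-epoxy-3α-(tert-butyldimethylsilyloxy)-5β-ethynyl-2β-methylcycloheptan-6β-ol
Conditions: t-BuOOH, n-BuLi, THF, −78 to −20 °C; then H2O
Reagents that add atoms: tert-butyl hydroperoxide, CC(C)(C)OO
Why: Nucleophilic (Weitz–Scheffer-type) epoxidation of the γ-hydroxy enone with lithium tert-butylperoxide, in which lithium bridging to the C6 hydroxyl should deliver the peroxide to C7 on the β face so that both new C–O bonds (C7 and C1) are β, syn to the C6 hydroxyl.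

Step 14
Reactants: 20 1α-acetyl-1β,7β-epoxy-3α-(tert-butyldimethylsilyloxy)-5β-ethynyl-2β-methylcycloheptan-6β-ol
Product: 21 1α-acetyl-3α-(tert-butyldimethylsilyloxy)-5β-ethynyl-1β,6β-dihydroxy-2β-methylcycloheptan-7α-yl 2-methylpropanoate
Conditions: i-PrCO2H, Ti(Oi-Pr)4, CH2Cl2, rt
Reagents that add atoms: 2-methylpropanoic acid, CC(C)C(=O)O
Why: Titanium-assisted opening of the 2,3-epoxy alcohol by the carboxylic acid, which can only proceed by SN2 attack at C7 because C1 is quaternary and acyl-substituted, and should therefore give the 7α-isobutyrate with inversion and the 1β tertiary alcohol with retention.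

Step 15
Reactants: 21 1α-acetyl-3α-(tert-butyldimethylsilyloxy)-5β-ethynyl-1β,6β-dihydroxy-2β-methylcycloheptan-7α-yl 2-methylpropanoate
Product: 22 cis-fused 11(13)-methylene-12,6β-olide: 1α-acetyl-3α-(tert-butyldimethylsilyloxy)-1β-hydroxy-2β-methyl-7α-(2-methylpropanoyloxy)cycloheptane carrying the α-methylene-γ-lactone across C5 (β-C11) and C6 (β-O)
Conditions: PdI2 (5 mol%), PBu3 (10 mol%), CO (3 atm), MeCN, 75 °C
Reagents that add atoms: carbon monoxide, [C-]#[O+]
Why: The C6 hydroxyl of 21 adds to CO bound to divalent palladium to give an alkoxycarbonylpalladium species, the cis C5 ethynyl group then inserts syn into its Pd–C bond, which forms the C12–C11 bond and closes the lactone, and protonolysis of the vinylpalladium by the alcohol releases 22 and returns the catalyst. The closest known reaction type is the palladium-catalysed cyclocarbonylation of homopropargylic alcohols such as cis-2-ethynylcycloalkanols to α-methylene-γ-butyrolactones. The γ-lactone is the only ring closed and it closes in the 5-exo-dig mode. No stereocentre is created here: the cis ring fusion is dictated by the existing C5 and C6 centres, and C11 is set afterwards (step 16) from the convex face of the bicycle formed in this step. The step needs chemoselectivity for the secondary C6 hydroxyl over the tertiary C1 hydroxyl and for 5-exo over 6-endo closure, both secured by the substrate, since only O6 can reach the internal alkyne carbon through a five-membered ring and syn insertion of a terminal alkyne places palladium on the terminal carbon.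

Step 16
Reactants: 22 α-methylene lactone (as named in step 15)
Product: 23 11,13-dihydro lactone: as 22 but with C11–H α and the C13 methyl group β
Conditions: H2 (1 atm), RhCl(PPh3)3 (10 mol%), benzene–EtOH, rt
Reagents that add atoms: none
Why: Homogeneous hydrogenation of the exocyclic 1,1-disubstituted alkene, which should add hydrogen from the convex α face of the cis-fused bicycle (the face of H-5 and H-6) and so set C11 with its methyl group β, without double-bond migration into the ring.

Step 17
Reactants: 23 11,13-dihydro lactone methyl ketone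
Product: 25 1α-(3-hydroxybutanoyl) analogue of 23 (both carbinol epimers), via dilithium enolate 24 (not isolated)
Conditions: LiN(SiMe3)2 (2.2 equiv), THF, −78 °C; then CH3CHO, −78 °C; then AcOH
Reagents that add atoms: acetaldehyde, CC=O
Why: Directed aldol addition of the kinetic lithium enolate of the methyl ketone (its only enolisable side, and more acidic than the lactone and ester α-hydrogens) to acetaldehyde, the configuration of the new carbinol being irrelevant because it is removed in step 18.

Step 18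
Reactants: 25 1α-(3-hydroxybutanoyl) analogue of 23
Product: 27 3-O-(tert-butyldimethylsilyl) ether of the target, via acetoxy ketone 26 (not isolated)
Conditions: Ac2O, DMAP, pyridine, CH2Cl2, 0 °C; then DBU, 0 °C to rt
Reagents that add atoms: none
Why: Acetylation of the secondary aldol hydroxyl (the tertiary C1 hydroxyl is too hindered to react) followed by E1cB elimination of acetate, which should give the thermodynamically favoured (E)-enone.

Step 19
Reactants: 27 3-O-(tert-butyldimethylsilyl) ether of the target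
Product: 28 CNP0268641.1
Conditions: HF·pyridine, THF, 0 °C to rt
Reagents that add atoms: none
Why: Fluoride-mediated cleavage of the secondary silyl ether under mildly acidic conditions, which should leave the enone, the lactone, the isobutyrate and the base-sensitive C11 configuration untouched.

Compound list
1 | 3-(trimethylsilyl)prop-2-ynal | C[Si](C)(C)C#CC=O | starting material
2 | 1-(triphenyl-λ5-phosphanylidene)propan-2-one | CC(=O)C=P(c1ccccc1)(c1ccccc1)c1ccccc1 | starting material
3 | (E)-6-(trimethylsilyl)hex-3-en-5-yn-2-one | CC(=O)/C=C/C#C[Si](C)(C)C | intermediate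
4 | (R,E)-6-(trimethylsilyl)hex-3-en-5-yn-2-ol | C[C@@H](O)/C=C/C#C[Si](C)(C)C | intermediate
5 | triethyl orthoacetate | CC(OCC)(OCC)OCC | starting material
6 | 1-ethoxyvinyl ether (ketene acetal) of 4 | C=C(OCC)O[C@H](C)/C=C/C#C[Si](C)(C)C | intermediate
7 | ethyl (R,E)-3-[(trimethylsilyl)ethynyl]hex-4-enoate | CCOC(=O)C[C@@H](C#C[Si](C)(C)C)/C=C/C | intermediate
8 | (R,E)-3-[(trimethylsilyl)ethynyl]hex-4-enal | O=CC[C@@H](C#C[Si](C)(C)C)/C=C/C | intermediate
9 | (S)-4-benzyl-3-propanoyloxazolidin-2-one | CCC(=O)N1[C@@H](Cc2ccccc2)COC1=O | starting material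
10 | (Z)-dibutylboron enolate of 9 | CCCCB(CCCC)O/C(=C\C)N1[C@@H](Cc2ccccc2)COC1=O | intermediate
11 | (S)-4-benzyl-3-[(2S,3R,5R,E)-3-hydroxy-2-methyl-5-[(trimethylsilyl)ethynyl]oct-6-enoyl]oxazolidin-2-one | O=C(N1[C@@H](Cc2ccccc2)COC1=O)[C@@H](C)[C@H](O)C[C@@H](C#C[Si](C)(C)C)/C=C/C | intermediate
12 | (2S,3R,5R,E)-3-hydroxy-N-methoxy-N,2-dimethyl-5-[(trimethylsilyl)ethynyl]oct-6-enamide | CON(C)C(=O)[C@@H](C)[C@H](O)C[C@@H](C#C[Si](C)(C)C)/C=C/C | intermediate
13 | (2S,3R,5R,E)-3-[(tert-butyldimethylsilyl)oxy]-N-methoxy-N,2-dimethyl-5-[(trimethylsilyl)ethynyl]oct-6-enamide | CON(C)C(=O)[C@@H](C)[C@H](O[Si](C)(C)C(C)(C)C)C[C@@H](C#C[Si](C)(C)C)/C=C/C | intermediate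
14 | (4S,5R,7R,E)-5-[(tert-butyldimethylsilyl)oxy]-4-methyl-7-[(trimethylsilyl)ethynyl]deca-1,8-dien-3-one | C=CC(=O)[C@@H](C)[C@H](O[Si](C)(C)C(C)(C)C)C[C@@H](C#C[Si](C)(C)C)/C=C/C | intermediate
15 | (4R,6R,7S)-6-[(tert-butyldimethylsilyl)oxy]-7-methyl-4-[(trimethylsilyl)ethynyl]cyclohept-2-en-1-one | O=C1[C@@H](C)[C@H](O[Si](C)(C)C(C)(C)C)C[C@@H](C#C[Si](C)(C)C)C=C1 | intermediate
16 | 1α-(1-ethoxyvinyl)-3α-(tert-butyldimethylsilyloxy)-2β-methyl-5β-[(trimethylsilyl)ethynyl]cyclohept-6-en-1β-ol | C=C(OCC)[C@]1(O)[C@@H](C)[C@H](O[Si](C)(C)C(C)(C)C)C[C@@H](C#C[Si](C)(C)C)C=C1 | intermediate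
17 | 1α-acetyl-3α-(tert-butyldimethylsilyloxy)-2β-methyl-5β-[(trimethylsilyl)ethynyl]cyclohept-6-en-1β-ol | CC(=O)[C@]1(O)[C@@H](C)[C@H](O[Si](C)(C)C(C)(C)C)C[C@@H](C#C[Si](C)(C)C)C=C1 | intermediate
18 | 1α-acetyl-3α-(tert-butyldimethylsilyloxy)-5β-ethynyl-2β-methylcyclohept-6-en-1β-ol | CC(=O)[C@]1(O)[C@@H](C)[C@H](O[Si](C)(C)C(C)(C)C)C[C@@H](C#C)C=C1 | intermediate
19 | 1-acetyl-3α-(tert-butyldimethylsilyloxy)-5β-ethynyl-2β-methylcyclohept-1(7)-en-6β-ol | CC(=O)C=1[C@@H](C)[C@H](O[Si](C)(C)C(C)(C)C)C[C@@H](C#C)[C@@H](O)C=1 | intermediate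
20 | 1α-acetyl-1β,7β-epoxy-3α-(tert-butyldimethylsilyloxy)-5β-ethynyl-2β-methylcycloheptan-6β-ol | CC(=O)[C@]12[C@@H](C)[C@H](O[Si](C)(C)C(C)(C)C)C[C@@H](C#C)[C@@H](O)[C@H]1O2 | intermediate
21 | 1α-acetyl-3α-(tert-butyldimethylsilyloxy)-5β-ethynyl-1β,6β-dihydroxy-2β-methylcycloheptan-7α-yl 2-methylpropanoate | CC(=O)[C@]1(O)[C@@H](C)[C@H](O[Si](C)(C)C(C)(C)C)C[C@@H](C#C)[C@@H](O)[C@@H]1OC(=O)C(C)C | intermediate
22 | cis-fused α-methylene-γ-lactone (C5 β-C11, C6 β-O) with 1α-acetyl, 1β-OH, 2β-CH3, 3α-OSi(t-Bu)Me2, 7α-isobutyrate | CC(=O)[C@]1(O)[C@@H](C)[C@H](O[Si](C)(C)C(C)(C)C)C[C@@H]2[C@@H](OC(=O)C2=C)[C@@H]1OC(=O)C(C)C | intermediate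
23 | 11,13-dihydro derivative of 22 (H-11 α, 13-CH3 β) | CC(=O)[C@]1(O)[C@@H](C)[C@H](O[Si](C)(C)C(C)(C)C)C[C@@H]2[C@@H](OC(=O)[C@@H]2C)[C@@H]1OC(=O)C(C)C | intermediate
24 | dilithium species of 23 (C1 alkoxide, methyl ketone enolate) | [Li]OC(=C)[C@]1(O[Li])[C@@H](C)[C@H](O[Si](C)(C)C(C)(C)C)C[C@@H]2[C@@H](OC(=O)[C@@H]2C)[C@@H]1OC(=O)C(C)C | intermediate
25 | 1α-(3-hydroxybutanoyl) analogue of 23 (carbinol epimers) | CC(O)CC(=O)[C@]1(O)[C@@H](C)[C@H](O[Si](C)(C)C(C)(C)C)C[C@@H]2[C@@H](OC(=O)[C@@H]2C)[C@@H]1OC(=O)C(C)C | intermediate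
26 | 1α-(3-acetoxybutanoyl) analogue of 23 | CC(OC(C)=O)CC(=O)[C@]1(O)[C@@H](C)[C@H](O[Si](C)(C)C(C)(C)C)C[C@@H]2[C@@H](OC(=O)[C@@H]2C)[C@@H]1OC(=O)C(C)C | intermediate
27 | 3-O-(tert-butyldimethylsilyl) ether of the target | C/C=C/C(=O)[C@]1(O)[C@@H](C)[C@H](O[Si](C)(C)C(C)(C)C)C[C@@H]2[C@@H](OC(=O)[C@@H]2C)[C@@H]1OC(=O)C(C)C | intermediate
28 | CNP0268641.1, (3R,3aS,5R,6S,7S,8S,8aR)-7-[(E)-but-2-enoyl]-5,7-dihydroxy-3,6-dimethyl-2-oxodecahydrocyclohepta[b]furan-8-yl 2-methylpropanoate | C/C=C/C(=O)[C@]1(O)[C@@H](C)[C@H](O)C[C@@H]2[C@@H](OC(=O)[C@@H]2C)[C@@H]1OC(=O)C(C)C | target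

Total step count: 19 steps.
Longest linear sequence: 19 steps (1 to 28); compounds 2, 5 and 9 enter as purchased building blocks.

Steps most likely to fail

Step 12. The allylic perrhenate ester may ionise instead of rearranging in a concerted way, which would scramble the configuration being relayed to C6, and the tertiary α-ketol may dehydrate. The fallback replaces the rhenium-oxo shift by a palladium-mediated ester shift. It sets out from 18: the tertiary hydroxyl is acetylated (Ac2O, Sc(OTf)3 cat., MeCN, −20 °C) to give the tertiary allylic acetate F1. PdCl2(MeCN)2 (5 mol%, THF, rt) then effects the suprafacial [3,3] shift of the allylic acetate by cyclisation-induced rearrangement to the conjugated 6β-acetate F2. Mild methanolysis (K2CO3, MeOH, 0 °C) returns to the route at 19.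

Step 14. The carboxylate may fail to reach the hindered C7, the Lewis acid may trigger an acyl shift of the epoxy ketone, and the ester may migrate between O7 and O6. The fallback changes the nucleophile and postpones the acylation. It sets out from 20: acid-catalysed hydrolysis (HClO4 cat., THF–H2O, 0 °C) with the smallest nucleophile should give the 1β,6β,7α-triol F3. Cyclocarbonylation under the conditions of step 15 should give the α-methylene lactone diol F4, because the 6β-hydroxyl is cis to the alkyne. Hydrogenation as in step 16 gives the dihydro lactone diol F5. 2-Methylpropanoyl chloride (pyridine, DMAP, CH2Cl2) then acylates the only remaining secondary hydroxyl, at C7, which returns to the route at 23.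

Step 15. The chelating α-ketol and hydroxy ester motifs may deactivate the palladium catalyst, or carbopalladation may be too slow at this hindered site. The fallback forms the same C12–C11 bond by a radical instead of an organopalladium closure. It sets out from 21: Se-phenyl carbonochloridoselenoate (pyridine, CH2Cl2, 0 °C) converts the C6 hydroxyl into the Se-phenyl selenocarbonate F6. Bu3SnH and AIBN (benzene, 80 °C, slow addition) generate the alkoxycarbonyl radical, which cyclises 5-exo-dig onto the ethynyl group; hydrogen transfer to the vinyl radical returns to the route at 22.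

Further compounds
F1 | step 12 | 1α-acetyl-3α-(tert-butyldimethylsilyloxy)-5β-ethynyl-2β-methylcyclohept-6-en-1β-yl acetate | CC(=O)[C@]1(OC(C)=O)[C@@H](C)[C@H](O[Si](C)(C)C(C)(C)C)C[C@@H](C#C)C=C1
F2 | step 12 | 1-acetyl-3α-(tert-butyldimethylsilyloxy)-5β-ethynyl-2β-methylcyclohept-1(7)-en-6β-yl acetate | CC(=O)C=1[C@@H](C)[C@H](O[Si](C)(C)C(C)(C)C)C[C@@H](C#C)[C@@H](OC(C)=O)C=1
F3 | step 14 | 1α-acetyl-3α-(tert-butyldimethylsilyloxy)-5β-ethynyl-2β-methylcycloheptane-1β,6β,7α-triol | CC(=O)[C@]1(O)[C@@H](C)[C@H](O[Si](C)(C)C(C)(C)C)C[C@@H](C#C)[C@@H](O)[C@@H]1O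
F4 | step 14 | 7α-hydroxy analogue of 22 (α-methylene lactone 1β,7α-diol) | CC(=O)[C@]1(O)[C@@H](C)[C@H](O[Si](C)(C)C(C)(C)C)C[C@@H]2[C@@H](OC(=O)C2=C)[C@@H]1O
F5 | step 14 | 7α-hydroxy analogue of 23 (11,13-dihydro lactone 1β,7α-diol) | CC(=O)[C@]1(O)[C@@H](C)[C@H](O[Si](C)(C)C(C)(C)C)C[C@@H]2[C@@H](OC(=O)[C@@H]2C)[C@@H]1O
F6 | step 15 | 6β-O-(phenylselanylcarbonyl) derivative of 21 (Se-phenyl selenocarbonate) | CC(=O)[C@]1(O)[C@@H](C)[C@H](O[Si](C)(C)C(C)(C)C)C[C@@H](C#C)[C@@H](OC(=O)[Se]c2ccccc2)[C@@H]1OC(=O)C(C)C
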